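**Strategy.** The ten-membered carbocycle is closed late at its C6–C7 bond (briarane numbering) by an intramolecular Nozaki–Hiyama–Kishi γ-chloroallylation. The step exploits the C6 chlorine sitting between the C5 exocyclic methylene (C16) and the oxygenated C7 of the γ-lactone. A C16 allylic bromide bearing the vinylic chlorine on C6 becomes an allylchromium that attacks a C7 α-hydroxy aldehyde through C6, forming the ring, the C6–Cl and C7–O stereocentres and the C5=C16 methylene in one operation. The precursor is a trans-1,2-disubstituted cyclohexane (C1, C10) carrying a chlorodienyl bromide arm and an aldehyde arm, built by Birch alkylation, a dioxolanone aldol and Ni/Cr coupling.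

Key step: step 30

Numbering used below: C1 quaternary carbon (Me-15), C2–C9 the chain of the ten-membered ring, C10–C14 the rest of the cyclohexane, C16 on C5, C17 (Me-18) and C19 the lactone carbons, Me-20 on C11; on the six-membered ring β is the face of Me-15.
Assumption: the (S)-auxiliary 2 is taken to steer the Birch methylation to the face that gives (1R)-6; were the sense opposite, the enantiomeric auxiliary would be used.
Remark: the C12 carbinol configuration in 13–48 is of no consequence (oxidised in step 32); the β-epimer is drawn.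

Step 1
Reactants: 1 2-methoxy-5-methylbenzoic acid; 2 (S)-2-(methoxymethyl)pyrrolidine
Product: 4 (S)-1-(2-methoxy-5-methylbenzoyl)-2-(methoxymethyl)pyrrolidine, via acid chloride 3 (not isolated)
Conditions: (COCl)2, DMF (cat.), CH2Cl2, 0 °C to rt; then 2, Et3N, CH2Cl2, 0 °C
Reagents that add atoms: none
Why: Amide formation through the acid chloride attaches the prolinol-ether auxiliary that will control the quaternary centre; no stereocentre is formed.

Step 2
Reactants: 4 benzamide
Product: 6 (1R)-2-methoxy-1,5-dimethylcyclohexa-2,5-diene-1-carboxamide of auxiliary 2, via potassium enolate 5 (not isolated)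
Conditions: K, NH3–THF, t-BuOH (1 equiv), −78 °C; then MeI, −78 °C
Reagents that add atoms: iodomethane CI
Why: Birch reduction–alkylation gives the 1,4-diene with OMe and methyl on sp2 carbons, and the chelated amide enolate should be methylated on the face away from the CH2OMe arm, setting quaternary C1.

Step 3
Reactants: 6 diene amide
Product: 7 (1R)-1,3-dimethyl-6-oxocyclohex-2-ene-1-carboxamide of auxiliary 2 (C14 ketone)
Conditions: 1 M HCl, MeOH, rt
Reagents that add atoms: water O
Why: Enol ether hydrolysis unmasks the C14 ketone, and the quaternary C1 keeps the C10=C11 alkene out of conjugation.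

Step 4
Reactants: 7 keto amide
Product: 8 (1R,6S)-6-hydroxy-1,3-dimethylcyclohex-2-ene-1-carboxamide of auxiliary 2 (14α-hydroxyl cis to the amide)
Conditions: NaBH4, MeOH, −20 °C
Reagents that add atoms: none
Why: Borohydride reduction in which hydride should approach C14 anti to the bulky carboxamide on C1 (Felkin–Anh), placing the hydroxyl cis to the C2 carbonyl.

Step 5
Reactants: 8 hydroxy amide
Product: 9 14α-butanoate of 8
Conditions: (PrCO)2O, Et3N, 4-(dimethylamino)pyridine (cat.), CH2Cl2, rt
Reagents that add atoms: butyric anhydride CCCC(=O)OC(=O)CCC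
Why: Pyridine-catalysed acylation installs the C14 butanoate while C14 is the only free hydroxyl.

Step 6
Reactants: 9 butanoate
Product: 10 enone (C12 ketone conjugated to C10=C11)
Conditions: Rh2(cap)4 (cap = caprolactamate, 1 mol %), t-BuOOH (aq), K2CO3, CH2Cl2, rt
Reagents that add atoms: tert-butyl hydroperoxide CC(C)(C)OO
Why: Rhodium-catalysed allylic oxidation should hit C12, the only ring allylic methylene, because C10 is flanked by the quaternary C1.

Step 7
Reactants: 10 enone
Product: 12 10β-vinyl-11β-methyl-12-ketone, via silyl enol ether 11 (not isolated)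
Conditions: CH2=CHMgBr, CuI (20 mol %), Me3SiCl, THF, −78 °C; then 1 M HCl, THF, 0 °C
Reagents that add atoms: vinylmagnesium bromide C=C[Mg]Br
Why: Copper-catalysed conjugate addition should deliver vinyl to C10 anti to the carboxamide and the C14 ester, and kinetic protonation of the silyl enol ether from the α face (away from the vinyl group and Me-15) sets C11 with its methyl cis to C9.

Step 8
Reactants: 12 ketone
Product: 13 12β-alcohol
Conditions: NaBH4, CeCl3·7H2O, MeOH, −40 °C
Reagents that add atoms: none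
Why: Luche reduction under non-basic conditions masks the ketone as a carbinol, which freezes the epimerisable C11 centre and protects the β-acyloxy ketone.

Step 9
Reactants: 13 alcohol
Product: 14 12β-tert-butyldimethylsilyl ether
Conditions: TBSOTf, 2,6-lutidine, CH2Cl2, 0 °C
Reagents that add atoms: tert-butyldimethylsilyl triflate CC(C)(C)[Si](C)(C)OS(=O)(=O)C(F)(F)F
Why: Silylation of the hindered secondary alcohol with the silyl triflate.

Step 10
Reactants: 14 vinyl compound
Product: 16 C9 aldehyde (10β-formyl), via ozonide 15 (not isolated)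
Conditions: O3, CH2Cl2, −78 °C; then PPh3, −78 °C to rt
Reagents that add atoms: ozone [O-][O+]=O
Why: Ozonolysis with reductive work-up cleaves the only alkene to the C9 aldehyde without touching C10.

Step 11
Reactants: 17 diethyl (S)-malate
Product: 19 diethyl (2S,3R)-2-hydroxy-3-methylbutanedioate, via dilithium dianion 18 (not isolated)
Conditions: LDA (2.2 equiv), THF, −78 to −20 °C; then MeI, −78 °C to rt
Reagents that add atoms: iodomethane CI
Why: Fráter–Seebach alkylation, in which the chelated alkoxide enolate is methylated anti to the carbinol oxygen, sets the future C17.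

Step 12
Reactants: 19 methylmalate diester
Product: 20 (2S,3R)-2-hydroxy-3-methylbutanedioic acid
Conditions: KOH, H2O–EtOH, rt; then HCl to pH 1
Reagents that add atoms: potassium hydroxide [K+].[OH-]
Why: Saponification of both esters at room temperature leaves both stereocentres untouched.

Step 13
Reactants: 20 diacid
Product: 21 (2R)-2-[(2S,4S)-2-tert-butyl-5-oxo-1,3-dioxolan-4-yl]propanoic acid
Conditions: t-BuCHO, p-toluenesulfonic acid (cat.), H2SO4 (cat.), pentane, reflux (water separator)
Reagents that add atoms: pivalaldehyde CC(C)(C)C=O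
Why: Acetalisation of the α-hydroxy acid gives the five-membered dioxolanone as the cis isomer, so the acetal carbon stores the C8 configuration (self-regeneration of stereocentres).

Step 14
Reactants: 21 dioxolanone acid
Product: 22 tert-butyl (2R)-2-[(2S,4S)-2-tert-butyl-5-oxo-1,3-dioxolan-4-yl]propanoate
Conditions: isobutene, H2SO4 (cat.), CH2Cl2, sealed vessel, rt
Reagents that add atoms: isobutene CC(C)=C
Why: Acid-catalysed addition to isobutene gives the tert-butyl ester, which resists alkoxide attack in steps 15–27.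

Step 15
Reactants: 22 dioxolanone ester; 16 C9 aldehyde
Product: 24 aldol adduct (C8–C9 bond; 9-hydroxyl; C8 in the dioxolanone), via lithium enolate 23 (not isolated)
Conditions: LDA, THF, −78 °C; then 16, −78 °C; AcOH quench at −78 °C
Reagents that add atoms: none
Why: Dioxolanone aldol in which the aldehyde enters anti to the tert-butyl group (C8), while Felkin–Anh attack on the aldehyde (C1 as the large group) and the chair Zimmerman–Traxler arrangement with the C17 branch cis to OLi both lead to the (9R) carbinol.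

Step 16
Reactants: 24 aldol adduct
Product: 25 C7,C8,C9-triol
Conditions: LiBH4, THF–MeOH, −20 to 0 °C
Reagents that add atoms: none
Why: Borohydride reduction of the activated acylal carbonyl (assisted by the C9 alkoxide) opens the dioxolanone to the C7 primary alcohol and C8 tertiary alcohol, while the hindered butanoate and tert-butyl ester and the amide should survive.

Step 17
Reactants: 25 triol
Product: 26 7-O-triethylsilyl ether
Conditions: Et3SiCl, imidazole, CH2Cl2, −20 °C
Reagents that add atoms: chlorotriethylsilane CC[Si](Cl)(CC)CC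
Why: Silylation is selective for the primary C7 hydroxyl over the hindered secondary C9 and tertiary C8 hydroxyls.

Step 18
Reactants: 26 silyl ether
Product: 27 9-acetate
Conditions: Ac2O, pyridine, 4-(dimethylamino)pyridine (cat.), CH2Cl2, 0 °C to rt
Reagents that add atoms: acetic anhydride CC(=O)OC(C)=O
Why: Acylation of the secondary C9 hydroxyl, with the tertiary C8 hydroxyl left free.

Step 19
Reactants: 27 amide acetate
Product: 29 C2 aldehyde (1-formyl), via zirconium hemiaminal 28 (not isolated)
Conditions: Cp2ZrHCl (3 equiv), THF, rt; then H2O, silica gel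
Reagents that add atoms: none
Why: Schwartz reagent reduces tertiary amides to aldehydes through a stable zirconated hemiaminal and is chemoselective over esters, releasing auxiliary 2 on hydrolysis.

Step 20
Reactants: 30 propargyl alcohol; 31 (E)-(2-bromovinyl)trimethylsilane
Product: 34 (Z)-3-chloro-2-[(E)-2-(trimethylsilyl)vinyl]prop-2-en-1-ol, via Grignard reagent 32 (not isolated), via magnesium chelate 33 (not isolated)
Conditions: 31, Mg, THF, 40 °C; then 30, CuI (10 mol %), THF, −10 °C to rt; then NCS, −30 °C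
Reagents that add atoms: N-chlorosuccinimide O=C1CCC(=O)N1Cl
Why: Copper-catalysed anti-carbomagnesiation of propargyl alcohol puts the alkenyl group on the internal carbon and magnesium on the terminal carbon in a five-membered chelate, so chlorination with retention fixes chlorine cis to the CH2O arm.

Step 21
Reactants: 34 chlorodienol
Product: 35 triethylsilyl ether of 34
Conditions: Et3SiCl, imidazole, CH2Cl2, 0 °C
Reagents that add atoms: chlorotriethylsilane CC[Si](Cl)(CC)CC
Why: Standard silylation of the primary allylic alcohol.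

Step 22
Reactants: 35 dienylsilane
Product: 36 (E)-dienyl iodide (C3–C6 and C16 fragment)
Conditions: NIS, MeCN–ClCH2CN, 0 °C
Reagents that add atoms: N-iodosuccinimide O=C1CCC(=O)N1I
Why: Iododesilylation by ipso attack at the silicon-bearing carbon proceeds with retention of the E geometry.

Step 23
Reactants: 29 C2 aldehyde; 36 dienyl iodide
Product: 38 dienyl carbinol (C2–C3 bond; C2 epimers), via alkenylchromium 37 (not isolated)
Conditions: CrCl2 (4 equiv), NiCl2 (2 mol %), DMSO, rt
Reagents that add atoms: none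
Why: Nozaki–Hiyama–Kishi alkenylation is selective for the aldehyde over esters and the free tertiary hydroxyl and leaves the vinylic chloride untouched; the C2 epimers converge in step 24.

Step 24
Reactants: 38 carbinol mixture
Product: 39 dienone (C2 ketone)
Conditions: Dess–Martin periodinane, NaHCO3, CH2Cl2, 0 °C to rt
Reagents that add atoms: none
Why: Dess–Martin oxidation of the only secondary alcohol gives one cross-conjugated chlorodienone.

Step 25
Reactants: 39 dienone
Product: 40 (2R)-carbinol
Conditions: (S)-Me-CBS oxazaborolidine C18H20BNO (20 mol %), catecholborane, toluene, −78 °C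
Reagents that add atoms: none
Why: Corey–Bakshi–Shibata reduction with the quaternary C1 as the large group and the dienyl group as the small one should deliver hydride to the face giving (2R), by analogy with acetophenone giving the (R)-alcohol.

Step 26
Reactants: 40 carbinol
Product: 41 2,9-diacetate
Conditions: Ac2O, pyridine, 4-(dimethylamino)pyridine (cat.), CH2Cl2, 0 °C to rt
Reagents that add atoms: acetic anhydride CC(=O)OC(C)=O
Why: Acylation of the secondary C2 hydroxyl; the tertiary C8 hydroxyl stays free.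

Step 27
Reactants: 41 bis(triethylsilyl) ether
Product: 42 C7,C16-diol
Conditions: pyridinium p-toluenesulfonate, MeOH–CH2Cl2, 0 °C
Reagents that add atoms: none
Why: Mild acidic methanolysis removes the two primary triethylsilyl ethers and leaves the secondary tert-butyldimethylsilyl ether, the esters and the chlorodiene intact.

Step 28
Reactants: 42 diol
Product: 43 C16 allylic bromide
Conditions: NBS, Me2S, CH2Cl2, −30 to 0 °C
Reagents that add atoms: N-bromosuccinimide O=C1CCC(=O)N1Br
Why: Corey–Kim halogenation converts only the allylic alkoxysulfonium salt into the bromide, while the saturated C7 alkoxysulfonium salt reverts to the alcohol on work-up.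

Step 29
Reactants: 43 bromo alcohol
Product: 44 C7 aldehyde (α-hydroxy aldehyde)
Conditions: Dess–Martin periodinane, NaHCO3, CH2Cl2, 0 °C
Reagents that add atoms: none
Why: Dess–Martin oxidation of the primary alcohol under neutral, amine-free conditions tolerates the allylic bromide and the adjacent tertiary hydroxyl.

Step 30
Reactants: 44 bromo aldehyde
Product: 46 ten-membered carbocycle (6S-chloride, 7R-hydroxyl, C5=C16 methylene), via allylchromium 45 (not isolated)
Conditions: CrCl2 (6 equiv), THF (2 mM, slow addition of 44), 0 °C to rt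
Reagents that add atoms: none
Why: Two equivalents of CrCl2 reduce the primary allylic bromide to a γ-chloroallylchromium species (trivalent chromium) whose σ–π interconversion erases the C5=C6 geometry, and this adds through C6 to the aldehyde in a chair-like six-membered Zimmerman–Traxler transition state. The closest known reactions are the CrCl2-mediated chloroallylation of aldehydes with 1,3-dihalopropenes, which gives anti-chlorohydrins, and Nozaki–Hiyama–Kishi allylative closures of ten-membered carbocycles. The ten-membered ring closes in a 10-exo-trig mode, C6 adding to the exocyclic C7=O. C6 is set relative to C7 by the chair transition state with chlorine trans to the CH2Cr arm (anti, 6S with 7R), and C7 by the C8 stereocentre: chromium bridges the aldehyde oxygen and the C8 hydroxyl, and the allyl unit, tethered through C9, should attack the face remote from the C17 branch. The step needs γ-regioselectivity (C6, not C16), chemoselectivity for the aldehyde over four esters and for the primary bromide over the secondary allylic chloride of the product, and cyclisation over oligomerisation. These are secured by chromium residing on the unhindered primary C16, by the mildness of the organochromium reagent, and by high dilution together with the trans-diequatorial C1 and C10 arms pointing toward each other.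

Step 31
Reactants: 46 hydroxy tert-butyl ester
Product: 48 γ-lactone with free 12-hydroxyl, via seco acid 47 (not isolated)
Conditions: CF3CO2H–CH2Cl2–H2O (20:79:1), 0 °C to rt; NaHCO3 work-up
Reagents that add atoms: none
Why: Acidolysis removes the tert-butyl ester and the silyl ether, and the freed C19 acid closes onto the C7 hydroxyl (5-exo-trig lactonisation) without changing any stereocentre.

Step 32
Reactants: 48 lactone alcohol
Product: 49 target compound (CNP0283653.2)
Conditions: Dess–Martin periodinane, NaHCO3, CH2Cl2, 0 °C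
Reagents that add atoms: none
Why: Dess–Martin oxidation of the last secondary alcohol gives the C12 ketone under non-basic conditions, which should preserve the kinetically set C11 centre and the β-butanoyloxy ketone.

**Compound list**

1 | 2-methoxy-5-methylbenzoic acid | COc1ccc(C)cc1C(O)=O | starting material
2 | (S)-2-(methoxymethyl)pyrrolidine | COC[C@@H]1CCCN1 | starting material
3 | 2-methoxy-5-methylbenzoyl chloride | COc1ccc(C)cc1C(Cl)=O | intermediate
4 | (S)-1-(2-methoxy-5-methylbenzoyl)-2-(methoxymethyl)pyrrolidine | COC[C@@H]1CCCN1C(=O)c1cc(C)ccc1OC | intermediate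
5 | potassium enolate of the Birch-reduced amide | COC[C@@H]1CCCN1C([O-])=C2C=C(C)CC=C2OC.[K+] | intermediate
6 | (1R)-2-methoxy-1,5-dimethylcyclohexa-2,5-diene-1-carboxamide of 2 | COC[C@@H]1CCCN1C(=O)[C@]2(C)C=C(C)CC=C2OC | intermediate
7 | (1R)-1,3-dimethyl-6-oxocyclohex-2-ene-1-carboxamide of 2 | COC[C@@H]1CCCN1C(=O)[C@]2(C)C=C(C)CCC2=O | intermediate
8 | (1R,6S)-6-hydroxy-1,3-dimethylcyclohex-2-ene-1-carboxamide of 2 | COC[C@@H]1CCCN1C(=O)[C@]2(C)C=C(C)CC[C@@H]2O | intermediate
9 | 14α-butanoate of 8 | COC[C@@H]1CCCN1C(=O)[C@]2(C)C=C(C)CC[C@@H]2OC(=O)CCC | intermediate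
10 | enone (C12 ketone, C10=C11) | COC[C@@H]1CCCN1C(=O)[C@]2(C)C=C(C)C(=O)C[C@@H]2OC(=O)CCC | intermediate
11 | trimethylsilyl enol ether (C11=C12) with 10β-vinyl | COC[C@@H]1CCCN1C(=O)[C@]2(C)[C@@H](C=C)C(C)=C(O[Si](C)(C)C)C[C@@H]2OC(=O)CCC | intermediate
12 | 10β-vinyl-11β-methyl-12-ketone | COC[C@@H]1CCCN1C(=O)[C@]2(C)[C@@H](C=C)[C@@H](C)C(=O)C[C@@H]2OC(=O)CCC | intermediate
13 | 12β-alcohol | COC[C@@H]1CCCN1C(=O)[C@]2(C)[C@@H](C=C)[C@@H](C)[C@@H](O)C[C@@H]2OC(=O)CCC | intermediate
14 | 12β-tert-butyldimethylsilyl ether | COC[C@@H]1CCCN1C(=O)[C@]2(C)[C@@H](C=C)[C@@H](C)[C@@H](O[Si](C)(C)C(C)(C)C)C[C@@H]2OC(=O)CCC | intermediate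
15 | ozonide (1,2,4-trioxolane at C9) | COC[C@@H]1CCCN1C(=O)[C@]2(C)[C@@H](C3OCOO3)[C@@H](C)[C@@H](O[Si](C)(C)C(C)(C)C)C[C@@H]2OC(=O)CCC | intermediate
16 | C9 aldehyde | COC[C@@H]1CCCN1C(=O)[C@]2(C)[C@@H](C=O)[C@@H](C)[C@@H](O[Si](C)(C)C(C)(C)C)C[C@@H]2OC(=O)CCC | intermediate
17 | diethyl (S)-malate | CCOC(=O)C[C@H](O)C(=O)OCC | starting material
18 | dilithium alkoxide enolate of 17 | CCOC([O-])=C[C@H]([O-])C(=O)OCC.[Li+].[Li+] | intermediate
19 | diethyl (2S,3R)-2-hydroxy-3-methylbutanedioate | CCOC(=O)[C@H](C)[C@H](O)C(=O)OCC | intermediate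
20 | (2S,3R)-2-hydroxy-3-methylbutanedioic acid | OC(=O)[C@H](C)[C@H](O)C(O)=O | intermediate
21 | (2R)-2-[(2S,4S)-2-tert-butyl-5-oxo-1,3-dioxolan-4-yl]propanoic acid | CC(C)(C)[C@H]1O[C@@H]([C@@H](C)C(O)=O)C(=O)O1 | intermediate
22 | tert-butyl (2R)-2-[(2S,4S)-2-tert-butyl-5-oxo-1,3-dioxolan-4-yl]propanoate | CC(C)(C)[C@H]1O[C@@H]([C@@H](C)C(=O)OC(C)(C)C)C(=O)O1 | intermediate
23 | lithium enolate of 22 | CC(C)(C)[C@H]1OC([C@@H](C)C(=O)OC(C)(C)C)=C([O-])O1.[Li+] | intermediate
24 | aldol adduct (9R-hydroxyl, C8 in dioxolanone) | COC[C@@H]1CCCN1C(=O)[C@]2(C)[C@@H]([C@@H](O)[C@]3(O[C@H](C(C)(C)C)OC3=O)[C@@H](C)C(=O)OC(C)(C)C)[C@@H](C)[C@@H](O[Si](C)(C)C(C)(C)C)C[C@@H]2OC(=O)CCC | intermediate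
25 | C7,C8,C9-triol | COC[C@@H]1CCCN1C(=O)[C@]2(C)[C@@H]([C@@H](O)[C@](CO)(O)[C@@H](C)C(=O)OC(C)(C)C)[C@@H](C)[C@@H](O[Si](C)(C)C(C)(C)C)C[C@@H]2OC(=O)CCC | intermediate
26 | 7-O-triethylsilyl ether | COC[C@@H]1CCCN1C(=O)[C@]2(C)[C@@H]([C@@H](O)[C@](CO[Si](CC)(CC)CC)(O)[C@@H](C)C(=O)OC(C)(C)C)[C@@H](C)[C@@H](O[Si](C)(C)C(C)(C)C)C[C@@H]2OC(=O)CCC | intermediate
27 | 9-acetate | COC[C@@H]1CCCN1C(=O)[C@]2(C)[C@@H]([C@@H](OC(C)=O)[C@](CO[Si](CC)(CC)CC)(O)[C@@H](C)C(=O)OC(C)(C)C)[C@@H](C)[C@@H](O[Si](C)(C)C(C)(C)C)C[C@@H]2OC(=O)CCC | intermediate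
28 | zirconium hemiaminal of 27 | COC[C@@H]1CCCN1C(O[Zr](Cl)(C1C=CC=C1)C1C=CC=C1)[C@]2(C)[C@@H]([C@@H](OC(C)=O)[C@](CO[Si](CC)(CC)CC)(O)[C@@H](C)C(=O)OC(C)(C)C)[C@@H](C)[C@@H](O[Si](C)(C)C(C)(C)C)C[C@@H]2OC(=O)CCC | intermediate
29 | C2 aldehyde | O=C[C@]2(C)[C@@H]([C@@H](OC(C)=O)[C@](CO[Si](CC)(CC)CC)(O)[C@@H](C)C(=O)OC(C)(C)C)[C@@H](C)[C@@H](O[Si](C)(C)C(C)(C)C)C[C@@H]2OC(=O)CCC | intermediate
30 | propargyl alcohol | C#CCO | starting material
31 | (E)-(2-bromovinyl)trimethylsilane | C[Si](C)(C)/C=C/Br | starting material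
32 | (E)-2-(trimethylsilyl)vinylmagnesium bromide | C[Si](C)(C)/C=C/[Mg]Br | intermediate
33 | five-membered alkenylmagnesium alkoxide chelate | C[Si](C)(C)/C=C/C1=C[Mg]OC1 | intermediate
34 | (Z)-3-chloro-2-[(E)-2-(trimethylsilyl)vinyl]prop-2-en-1-ol | Cl/C=C(\CO)/C=C/[Si](C)(C)C | intermediate
35 | triethylsilyl ether of 34 | Cl/C=C(\CO[Si](CC)(CC)CC)/C=C/[Si](C)(C)C | intermediate
36 | (E)-dienyl iodide (chlorine cis to the CH2OSiEt3 arm) | Cl/C=C(\CO[Si](CC)(CC)CC)/C=C/I | intermediate
37 | alkenylchromium dichloride from 36 | Cl/C=C(\CO[Si](CC)(CC)CC)/C=C/[Cr](Cl)Cl | intermediate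
38 | dienyl carbinol (C2 epimers) | Cl/C=C(\CO[Si](CC)(CC)CC)/C=C/C(O)[C@]2(C)[C@@H]([C@@H](OC(C)=O)[C@](CO[Si](CC)(CC)CC)(O)[C@@H](C)C(=O)OC(C)(C)C)[C@@H](C)[C@@H](O[Si](C)(C)C(C)(C)C)C[C@@H]2OC(=O)CCC | intermediate
39 | dienone (C2 ketone) | Cl/C=C(\CO[Si](CC)(CC)CC)/C=C/C(=O)[C@]2(C)[C@@H]([C@@H](OC(C)=O)[C@](CO[Si](CC)(CC)CC)(O)[C@@H](C)C(=O)OC(C)(C)C)[C@@H](C)[C@@H](O[Si](C)(C)C(C)(C)C)C[C@@H]2OC(=O)CCC | intermediate
40 | (2R)-carbinol | Cl/C=C(\CO[Si](CC)(CC)CC)/C=C/[C@@H](O)[C@]2(C)[C@@H]([C@@H](OC(C)=O)[C@](CO[Si](CC)(CC)CC)(O)[C@@H](C)C(=O)OC(C)(C)C)[C@@H](C)[C@@H](O[Si](C)(C)C(C)(C)C)C[C@@H]2OC(=O)CCC | intermediate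
41 | 2,9-diacetate | Cl/C=C(\CO[Si](CC)(CC)CC)/C=C/[C@@H](OC(C)=O)[C@]2(C)[C@@H]([C@@H](OC(C)=O)[C@](CO[Si](CC)(CC)CC)(O)[C@@H](C)C(=O)OC(C)(C)C)[C@@H](C)[C@@H](O[Si](C)(C)C(C)(C)C)C[C@@H]2OC(=O)CCC | intermediate
42 | C7,C16-diol | Cl/C=C(\CO)/C=C/[C@@H](OC(C)=O)[C@]2(C)[C@@H]([C@@H](OC(C)=O)[C@](CO)(O)[C@@H](C)C(=O)OC(C)(C)C)[C@@H](C)[C@@H](O[Si](C)(C)C(C)(C)C)C[C@@H]2OC(=O)CCC | intermediate
43 | C16 allylic bromide | Cl/C=C(\CBr)/C=C/[C@@H](OC(C)=O)[C@]2(C)[C@@H]([C@@H](OC(C)=O)[C@](CO)(O)[C@@H](C)C(=O)OC(C)(C)C)[C@@H](C)[C@@H](O[Si](C)(C)C(C)(C)C)C[C@@H]2OC(=O)CCC | intermediate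
44 | bromo α-hydroxy aldehyde (cyclisation precursor) | Cl/C=C(\CBr)/C=C/[C@@H](OC(C)=O)[C@]2(C)[C@@H]([C@@H](OC(C)=O)[C@](C=O)(O)[C@@H](C)C(=O)OC(C)(C)C)[C@@H](C)[C@@H](O[Si](C)(C)C(C)(C)C)C[C@@H]2OC(=O)CCC | intermediate
45 | allylchromium dichloride from 44 | Cl/C=C(\C[Cr](Cl)Cl)/C=C/[C@@H](OC(C)=O)[C@]2(C)[C@@H]([C@@H](OC(C)=O)[C@](C=O)(O)[C@@H](C)C(=O)OC(C)(C)C)[C@@H](C)[C@@H](O[Si](C)(C)C(C)(C)C)C[C@@H]2OC(=O)CCC | intermediate
46 | ten-membered carbocycle (6S-Cl, 7R-OH, tert-butyl ester) | C=C1/C=C/[C@@H](OC(C)=O)[C@]2(C)[C@@H]([C@@H](OC(C)=O)[C@](O)([C@@H](C)C(=O)OC(C)(C)C)[C@@H](O)[C@H]1Cl)[C@@H](C)[C@@H](O[Si](C)(C)C(C)(C)C)C[C@@H]2OC(=O)CCC | intermediate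
47 | seco acid (C19 acid, 7- and 12-hydroxyls free) | C=C1/C=C/[C@@H](OC(C)=O)[C@]2(C)[C@@H]([C@@H](OC(C)=O)[C@](O)([C@@H](C)C(O)=O)[C@@H](O)[C@H]1Cl)[C@@H](C)[C@@H](O)C[C@@H]2OC(=O)CCC | intermediate
48 | γ-lactone with 12β-hydroxyl | C=C1/C=C/[C@@H](OC(C)=O)[C@]2(C)[C@@H]([C@@H](OC(C)=O)[C@]3(O)[C@@H](C)C(=O)O[C@H]3[C@H]1Cl)[C@@H](C)[C@@H](O)C[C@@H]2OC(=O)CCC | intermediate
49 | CNP0283653.2 | C=C1/C=C/[C@@H](OC(C)=O)[C@]2(C)[C@@H]([C@@H](OC(C)=O)[C@]3(O)[C@@H](C)C(=O)O[C@H]3[C@H]1Cl)[C@@H](C)C(=O)C[C@@H]2OC(=O)CCC | target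

**Step count.** Total: 32 steps. Longest linear sequence: 25 steps (steps 1–10, 15–19, 23–32).

**Steps most likely to fail**

Step 30. The ring closure may lose out to oligomerisation, excess CrCl2 may reduce the secondary allylic chloride of the product, or the facial selectivity at C7 may be poor. The fallback sets out from 44: stannylation of the allylic bromide with hexabutylditin and Pd(PPh3)4 in THF should give the allylstannane aldehyde F1. Treatment of F1 with InCl3 in MeCN at −40 °C transmetalates it to an allylindium dichloride, which cyclises through a chair transition state (anti) with no reducing metal present once the chlorohydrin exists. The fallback comes back to the route at 46.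

Step 15. The lithium enolate may deprotonate the hindered, enolisable aldehyde 16 (epimerising C10) or the adduct may revert by retro-aldol. The fallback sets out from 22: LDA and Me3SiCl at −78 °C give the trimethylsilyl ketene acetal F2. A Mukaiyama aldol of F2 with 16 under BF3·OEt2 in CH2Cl2 at −78 °C runs without base; the tert-butyl group still shields one enolate face and the Felkin–Anh preference still fixes the aldehyde face, so the same diastereomer is expected after aqueous work-up. The fallback comes back at 24.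

Step 19. Reduction of the very hindered amide may stall, or the esters may be attacked on forcing. The fallback sets out from 27: hydrosilylation with 1,1,3,3-tetramethyldisiloxane catalysed by IrCl(CO)(PPh3)2 in toluene at rt should stop at the O-silyl hemiaminal F3, a catalytic method known to spare esters. Hydrolysis of F3 with aqueous AcOH–THF releases the aldehyde, and the fallback comes back at 29.

**Further compounds**

F1 | step 30 | allylstannane aldehyde (C16–SnBu3 analogue of 44) | Cl/C=C(\C[Sn](CCCC)(CCCC)CCCC)/C=C/[C@@H](OC(C)=O)[C@]2(C)[C@@H]([C@@H](OC(C)=O)[C@](C=O)(O)[C@@H](C)C(=O)OC(C)(C)C)[C@@H](C)[C@@H](O[Si](C)(C)C(C)(C)C)C[C@@H]2OC(=O)CCC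
F2 | step 15 | trimethylsilyl ketene acetal of 22 | CC(C)(C)[C@H]1OC([C@@H](C)C(=O)OC(C)(C)C)=C(O[Si](C)(C)C)O1
F3 | step 19 | O-silyl hemiaminal of 27 | COC[C@@H]1CCCN1C(O[Si](C)(C)O[SiH](C)C)[C@]2(C)[C@@H]([C@@H](OC(C)=O)[C@](CO[Si](CC)(CC)CC)(O)[C@@H](C)C(=O)OC(C)(C)C)[C@@H](C)[C@@H](O[Si](C)(C)C(C)(C)C)C[C@@H]2OC(=O)CCC
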